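What matters in this flask is the leftover: a racemate goes in, a single-handed free catalyst works on it, and what stays behind should be mostly right-handed substrate. The north run is this same flask, followed so far.

- north: left-handed substrate 0.28 M; right-handed substrate 0.28 M; gas 120 mM (held); free catalyst 0.56 mM; the very flask that is asked about, followed so far
- flask: left-handed substrate 0.28 M; gas 120 mM (held); free catalyst 0.56 mM; right-handed substrate 0.28 M; time 10 d

north run (percent of the left-handed substrate and right-handed substrate together charged)

| time / d | right-handed substrate / % | left-handed substrate / % |
|---|---|---|
| 0.833 | 44 | 33 |
| 1.67 | 46 | 17 |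
| 2.50 | 39 | 11 |
| 3.00 | 38 | 3 |
| 4.00 | 30 | 1 |

(each reading ± 2 percentage points)

1. whether the excess of right-handed substrate over left-handed substrate among what is left of the two reaches 95% by 10 d (yes / no)
2. the highest excess of right-handed substrate over left-handed substrate among what is left of the two up to 10 d

- free catalyst is single-handed; left-handed substrate and right-handed substrate are mirror images of each other, charged as a racemate, each of them at the stated concentration
- at the start none of the gas is in solution

I reckon with rates. Each substrate loses, per day, a share of what is left of it. I assume that any slowing of the catalyst, including a lag while the gas dissolves, divides both rates by the same factor and so leaves their ratio standing. That ratio is the selectivity factor: how many times faster the left-handed substrate loses its share than the right-handed substrate does. Pooling the readings at 2.50 d, 3.00 d and 4.00 d, I read it as 7.97, with wide scatter.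

If a fraction x of the right-handed charge is left, left-handed per right-handed stands at x to the power of the factor less one. An excess of 95% means a ratio of 0.0256, so x must reach 59.1%. The reading at 4.00 d gives 60.0%, about there already. The right-handed substrate is losing 0.175 d⁻¹. If that rate holds, x falls to 21.0% by 10 d, and the ratio to 1.89 × 10⁻⁵.

The forecast says yes and 99.5%, on the grounds of “slightly more conversion, so I expect yes”. My top stands higher than the forecast's.

The flask gives yes and >99.9%.

    free catalyst + left-handed substrate ⇌ catalyst intermediate A (K = 22.0 L mol⁻¹, k = 3400 L mol⁻¹ h⁻¹)
    free catalyst + right-handed substrate ⇌ catalyst intermediate B (K = 5.90 L mol⁻¹, k = 4600 L mol⁻¹ h⁻¹)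
    reagent + catalyst intermediate A → free catalyst + left-handed product (k = 130 L mol⁻¹ h⁻¹)
    reagent + catalyst intermediate B → free catalyst + right-handed product (k = 52.0 L mol⁻¹ h⁻¹)
    2 free catalyst ⇌ resting dimer, settled at all times (K = 570 L mol⁻¹)
    gas ⇌ reagent, rate k6*(csat - [reagent]) (kL = 4.50 h⁻¹)
    free catalyst ⇌ dormant form (K = 0.410, k = 0.00480 h⁻¹)

The excess reaches 95% at 3.95 d, with 61.4% of the right-handed charge left, against my 59.1%. The forward step of the left-handed substrate alone has a half-life of 0.36 h, short against 10 d. Its backward turnover, though, is 91% of the forward one. Read back from that point of this flask, the factor is 8.51. With half the free catalyst the flask ends at an excess of 99.1%, and if the factor holds there, my reckoning puts the right-handed substrate left at about 49.0% of its charge.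

The runs were generated by integration with made-up constants; noise was put on by code.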